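## Retrosynthetic overview

- The last two operations are global hydrogenolysis of eleven O-benzyl groups and acylation of the free C3–OH of the second chroman with a protected gallic acid; that C3–OH comes from a C3–B bond.
- The key disconnection is the bond between C2 of the gallate-bearing chroman and C7 of the benzotropolone. It is made together with the C3–B bond by an enantioselective syn-1,2-arylboration of an achiral 4H-chromene with a 7-bromobenzotropolone.
- The enabling feature is that the cis pair C2-aryl/C3-oxygen on the pyran ring is the imprint of a syn addition to a planar C2=C3 enol-ether bond, and that C7 of the seven-membered ring is a vinylic carbon next to C6–O that can carry bromine.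
- Ring order: the seven-membered tropolone ring is formed first, by oxidative condensation of the catechol ring of (−)-epicatechin with 4-bromopyrogallol (loss of CO2). The pyran ring of the second chroman is closed by Claisen rearrangement and ring-closing metathesis before the coupling. No ring is formed after the key step.

Key step: step 9

Remark: the tropolone is drawn as the 5-oxo/6-oxy tautomer and its benzyl ether is taken to sit on O-6; an O-5 ether isomer would react alike and give the same tropolone on debenzylation.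

## Route

Step 1
Reactants: 1 1-bromo-2,3,4-trimethoxybenzene
Product: 2 4-bromobenzene-1,2,3-triol (4-bromopyrogallol)
Conditions: BBr3, CH2Cl2, −78 °C to rt; H2O work-up
Reagents that add atoms: none
Why: Threefold Lewis-acid cleavage of aryl methyl ethers (BBr3 demethylation) should leave the aryl C–Br bond untouched; no stereocentre is involved.

Step 2
Reactants: 3 (−)-epicatechin [(2R,3R)]; 2 4-bromobenzene-1,2,3-triol
Product: 5 (2R,3R)-2-(7-bromo-3,4,6-trihydroxy-5-oxo-5H-benzo[7]annulen-1-yl)chromane-3,5,7-triol, via epicatechin o-quinone 4 (not isolated)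
Conditions: horseradish peroxidase (cat.), aq. H2O2 (added in portions), acetone/citrate–phosphate buffer pH 5, rt
Reagents that add atoms: none
Why: Oxidative benzotropolone (purpurogallin-type) condensation as in theaflavin formation: the catechol ring of 3 is oxidised to quinone 4, C6 of 2 adds to it in a Michael addition, and reoxidation, carbonyl addition to a bicyclo[3.2.1]octane adduct and oxidative decarboxylation (C1 of 2 lost as CO2) close the seven-membered ring so that the bromine-bearing C4 of 2 becomes C7, while the two stereocentres of 3 are not involved at pH 5.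

Step 3
Reactants: 5 (2R,3R)-2-(7-bromo-3,4,6-trihydroxy-5-oxo-5H-benzo[7]annulen-1-yl)chromane-3,5,7-triol
Product: 6 1-[(2R,3R)-5,7-bis(benzyloxy)-3-hydroxychroman-2-yl]-3,4,6-tris(benzyloxy)-7-bromo-5H-benzo[7]annulen-5-one
Conditions: BnBr, K2CO3, DMF, rt to 50 °C
Reagents that add atoms: benzyl bromide, BrCc1ccccc1
Why: Williamson etherification of the five acidic hydroxyls (four phenols and the tropolone OH) should occur while carbonate leaves the secondary alcohol alone; the stereocentres are not touched.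

Step 4
Reactants: 6 1-[(2R,3R)-5,7-bis(benzyloxy)-3-hydroxychroman-2-yl]-3,4,6-tris(benzyloxy)-7-bromo-5H-benzo[7]annulen-5-one
Product: 7 1-[(2R,3R)-3,5,7-tris(benzyloxy)chroman-2-yl]-3,4,6-tris(benzyloxy)-7-bromo-5H-benzo[7]annulen-5-one
Conditions: NaH, BnBr, Bu4NI (cat.), THF/DMF, 0 °C to rt
Reagents that add atoms: benzyl bromide, BrCc1ccccc1
Why: Williamson etherification of the secondary alkoxide caps the only remaining hydroxyl (and any phenol left from step 3), so that later only the new chroman carries a free 3-OH; with all phenols capped no quinone-methide path for C2 epimerisation is open.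

Step 5
Reactants: 8 3,5-bis(benzyloxy)phenol
Product: 9 1-(allyloxy)-3,5-bis(benzyloxy)benzene
Conditions: allyl bromide, K2CO3, acetone, reflux
Reagents that add atoms: allyl bromide, C=CCBr
Why: Williamson O-allylation of a phenol; no stereocentre is involved.

Step 6
Reactants: 9 1-(allyloxy)-3,5-bis(benzyloxy)benzene
Product: 10 2-allyl-3,5-bis(benzyloxy)phenol
Conditions: N,N-diethylaniline, 190 °C
Reagents that add atoms: none
Why: Aromatic Claisen rearrangement ([3,3]); the two ortho positions are equivalent by symmetry, so one regioisomer should form.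

Step 7
Reactants: 10 2-allyl-3,5-bis(benzyloxy)phenol
Product: 11 2-allyl-1,5-bis(benzyloxy)-3-(ethenyloxy)benzene
Conditions: vinyl acetate, [Ir(cod)Cl]2 (cat.), Na2CO3, toluene, 100 °C
Reagents that add atoms: vinyl acetate, CC(=O)OC=C
Why: Iridium-catalysed transfer vinylation of a phenol with vinyl acetate gives the aryl vinyl ether without touching the allyl group or the benzyl ethers.

Step 8
Reactants: 11 2-allyl-1,5-bis(benzyloxy)-3-(ethenyloxy)benzene
Product: 12 5,7-bis(benzyloxy)-4H-chromene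
Conditions: Grubbs II (cat.), 1,4-benzoquinone (cat.), toluene, 60 °C
Reagents that add atoms: none
Why: Ring-closing metathesis between the allyl and vinyl-ether alkenes closes the six-membered pyran ring as a cyclic enol ether with loss of ethene; benzoquinone suppresses ruthenium-hydride isomerisation of the allyl group.

Step 9
Reactants: 7 1-[(2R,3R)-3,5,7-tris(benzyloxy)chroman-2-yl]-3,4,6-tris(benzyloxy)-7-bromo-5H-benzo[7]annulen-5-one; 12 5,7-bis(benzyloxy)-4H-chromene
Product: 13 3,4,6-tris(benzyloxy)-7-[(2S,3R)-5,7-bis(benzyloxy)-3-(4,4,5,5-tetramethyl-1,3,2-dioxaborolan-2-yl)chroman-2-yl]-1-[(2R,3R)-3,5,7-tris(benzyloxy)chroman-2-yl]-5H-benzo[7]annulen-5-one (2,3-cis; the spatial arrangement is that of the target, the descriptor at C2 changes because boron lowers the priority of C3)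
Conditions: B2pin2, NiBr2·DME (10 mol%), chiral bis(oxazoline) ligand (12 mol%, enantiomer selected for the 2S,3R product), KOt-Bu, DMA, 0 °C to rt; 12 in excess
Reagents that add atoms: bis(pinacolato)diboron, CC1(C)OB(OC1(C)C)B1OC(C)(C)C(C)(C)O1
Why: Proposed new method: a chiral bis(oxazoline)–nickel boryl species, formed from B2pin2 and tert-butoxide, should add syn across the C2=C3 enol-ether double bond of achiral 12 with boron at C3 and nickel at the oxygen-bearing C2, after which the alkylnickel takes up the vinylic C7–Br bond of 7 by oxidative addition and C2–C7 reductive elimination occurs with retention. The closest known reaction type is the nickel-catalysed syn-1,2-arylboration (carboboration) of cyclic alkenes with aryl bromides and B2pin2, shown in racemic or substrate-controlled form on endocyclic enecarbamates and cyclic enol ethers such as glycals, while enantioselective arylborations with chiral ligands are known for alkenylarenes; new here is ligand-controlled face selection on a cyclic enol ether with a bromotropolone partner. No ring is closed in this step. Both stereocentres of the second chroman are created here: the 2,3-cis relationship follows from syn migratory insertion and stereoretentive C–C bond formation, and the absolute configuration from the chiral ligand, since the remote epicatechin unit of 7 cannot bias the faces of the planar chromene. The step needs regioselectivity (aryl at C2), secured by the preference for the metal at the α-oxygenated carbon as in glycal carboboration, and chemoselectivity of the boryl-metal for the enol ether over the tropolone ring and over direct borylation of C7–Br, for which 12 is used in excess; bulky tert-butoxide is chosen so that no alkoxide exchange occurs at the vinylogous ester C6–OBn.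

Step 10
Reactants: 13 the 2,3-cis C3-boronate from step 9
Product: 14 3,4,6-tris(benzyloxy)-7-[(2R,3R)-5,7-bis(benzyloxy)-3-hydroxychroman-2-yl]-1-[(2R,3R)-3,5,7-tris(benzyloxy)chroman-2-yl]-5H-benzo[7]annulen-5-one
Conditions: NaBO3·4H2O, THF/H2O, 0 °C to rt
Reagents that add atoms: sodium perborate, [Na+].[O-]OB=O
Why: Perborate oxidation of a secondary alkylboronic ester proceeds by 1,2-migration of C3 from boron to oxygen with retention, so the 2,3-cis alcohol (2R,3R by CIP) should result; the mild oxidant should spare the benzyloxytropone.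

Step 11
Reactants: 14 the 2,3-cis alcohol from step 10; 15 3,4,5-tris(benzyloxy)benzoic acid
Product: 16 (2R,3R)-5,7-bis(benzyloxy)-2-{3,4,6-tris(benzyloxy)-5-oxo-1-[(2R,3R)-3,5,7-tris(benzyloxy)chroman-2-yl]-5H-benzo[7]annulen-7-yl}chroman-3-yl 3,4,5-tris(benzyloxy)benzoate
Conditions: EDC·HCl, DMAP, CH2Cl2, rt
Reagents that add atoms: none
Why: Steglich esterification of the only free hydroxyl (the axial C3–OH of the new chroman) acylates on oxygen without touching a stereocentre, as in known gallate syntheses of 2,3-cis flavan-3-ols.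

Step 12
Reactants: 16 the perbenzylated gallate from step 11
Product: 17 (2R,3R)-5,7-dihydroxy-2-{3,4,6-trihydroxy-5-oxo-1-[(2R,3R)-3,5,7-trihydroxychroman-2-yl]-5H-benzo[7]annulen-7-yl}chroman-3-yl 3,4,5-trihydroxybenzoate (CNP0125877.1)
Conditions: H2 (1 atm), Pd(OH)2/C, THF/MeOH, rt
Reagents that add atoms: none
Why: Heterogeneous hydrogenolysis should cleave all eleven O-benzyl groups (ten aryl-type ethers and one alkyl ether) under neutral conditions that neither hydrolyse nor migrate the gallate and do not touch the four stereocentres; the reaction is stopped after the hydrogen uptake for debenzylation to spare the tropolone ring.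

## Compound list

1 | 1-bromo-2,3,4-trimethoxybenzene | COc1ccc(Br)c(OC)c1OC | starting material
2 | 4-bromobenzene-1,2,3-triol | Oc1ccc(Br)c(O)c1O | intermediate
3 | (−)-epicatechin, (2R,3R) | O[C@@H]1Cc2c(O)cc(O)cc2O[C@@H]1c1ccc(O)c(O)c1 | starting material
4 | epicatechin o-quinone, 4-[(2R,3R)-3,5,7-trihydroxychroman-2-yl]cyclohexa-3,5-diene-1,2-dione | O[C@@H]1Cc2c(O)cc(O)cc2O[C@@H]1C1=CC(=O)C(=O)C=C1 | intermediate (not isolated)
5 | (2R,3R)-2-(7-bromo-3,4,6-trihydroxy-5-oxo-5H-benzo[7]annulen-1-yl)chromane-3,5,7-triol | Brc1ccc2c([C@H]3Oc4cc(O)cc(O)c4C[C@H]3O)cc(O)c(O)c2c(=O)c1O | intermediate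
6 | 1-[(2R,3R)-5,7-bis(benzyloxy)-3-hydroxychroman-2-yl]-3,4,6-tris(benzyloxy)-7-bromo-5H-benzo[7]annulen-5-one | Brc1ccc2c([C@H]3Oc4cc(OCc5ccccc5)cc(OCc5ccccc5)c4C[C@H]3O)cc(OCc3ccccc3)c(OCc3ccccc3)c2c(=O)c1OCc1ccccc1 | intermediate
7 | 1-[(2R,3R)-3,5,7-tris(benzyloxy)chroman-2-yl]-3,4,6-tris(benzyloxy)-7-bromo-5H-benzo[7]annulen-5-one | Brc1ccc2c([C@H]3Oc4cc(OCc5ccccc5)cc(OCc5ccccc5)c4C[C@H]3OCc3ccccc3)cc(OCc3ccccc3)c(OCc3ccccc3)c2c(=O)c1OCc1ccccc1 | intermediate
8 | 3,5-bis(benzyloxy)phenol | Oc1cc(OCc2ccccc2)cc(OCc2ccccc2)c1 | starting material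
9 | 1-(allyloxy)-3,5-bis(benzyloxy)benzene | C=CCOc1cc(OCc2ccccc2)cc(OCc2ccccc2)c1 | intermediate
10 | 2-allyl-3,5-bis(benzyloxy)phenol | C=CCc1c(O)cc(OCc2ccccc2)cc1OCc1ccccc1 | intermediate
11 | 2-allyl-1,5-bis(benzyloxy)-3-(ethenyloxy)benzene | C=CCc1c(OC=C)cc(OCc2ccccc2)cc1OCc1ccccc1 | intermediate
12 | 5,7-bis(benzyloxy)-4H-chromene | C1=COc2cc(OCc3ccccc3)cc(OCc3ccccc3)c2C1 | intermediate
13 | 3,4,6-tris(benzyloxy)-7-[(2S,3R)-5,7-bis(benzyloxy)-3-(4,4,5,5-tetramethyl-1,3,2-dioxaborolan-2-yl)chroman-2-yl]-1-[(2R,3R)-3,5,7-tris(benzyloxy)chroman-2-yl]-5H-benzo[7]annulen-5-one | CC1(C)OB(OC1(C)C)[C@@H]1Cc2c(OCc3ccccc3)cc(OCc3ccccc3)cc2O[C@@H]1c1ccc2c([C@H]3Oc4cc(OCc5ccccc5)cc(OCc5ccccc5)c4C[C@H]3OCc3ccccc3)cc(OCc3ccccc3)c(OCc3ccccc3)c2c(=O)c1OCc1ccccc1 | intermediate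
14 | 3,4,6-tris(benzyloxy)-7-[(2R,3R)-5,7-bis(benzyloxy)-3-hydroxychroman-2-yl]-1-[(2R,3R)-3,5,7-tris(benzyloxy)chroman-2-yl]-5H-benzo[7]annulen-5-one | O[C@@H]1Cc2c(OCc3ccccc3)cc(OCc3ccccc3)cc2O[C@@H]1c1ccc2c([C@H]3Oc4cc(OCc5ccccc5)cc(OCc5ccccc5)c4C[C@H]3OCc3ccccc3)cc(OCc3ccccc3)c(OCc3ccccc3)c2c(=O)c1OCc1ccccc1 | intermediate
15 | 3,4,5-tris(benzyloxy)benzoic acid | OC(=O)c1cc(OCc2ccccc2)c(OCc2ccccc2)c(OCc2ccccc2)c1 | starting material
16 | (2R,3R)-5,7-bis(benzyloxy)-2-{3,4,6-tris(benzyloxy)-5-oxo-1-[(2R,3R)-3,5,7-tris(benzyloxy)chroman-2-yl]-5H-benzo[7]annulen-7-yl}chroman-3-yl 3,4,5-tris(benzyloxy)benzoate | O=C(O[C@@H]1Cc2c(OCc3ccccc3)cc(OCc3ccccc3)cc2O[C@@H]1c1ccc2c([C@H]3Oc4cc(OCc5ccccc5)cc(OCc5ccccc5)c4C[C@H]3OCc3ccccc3)cc(OCc3ccccc3)c(OCc3ccccc3)c2c(=O)c1OCc1ccccc1)c1cc(OCc2ccccc2)c(OCc2ccccc2)c(OCc2ccccc2)c1 | intermediate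
17 | (2R,3R)-5,7-dihydroxy-2-{3,4,6-trihydroxy-5-oxo-1-[(2R,3R)-3,5,7-trihydroxychroman-2-yl]-5H-benzo[7]annulen-7-yl}chroman-3-yl 3,4,5-trihydroxybenzoate | O=C(O[C@@H]1Cc2c(O)cc(O)cc2O[C@@H]1c1ccc2c([C@H]3Oc4cc(O)cc(O)c4C[C@H]3O)cc(O)c(O)c2c(=O)c1O)c1cc(O)c(O)c(O)c1 | target

## Step count and risks

Total step count: 12. Longest linear sequence: 8 steps (1 → 2 → 5 → 6 → 7 → 13 → 14 → 16 → 17, or equally 8 → 9 → 10 → 11 → 12 → 13 → 14 → 16 → 17).

Steps most likely to fail:

1. Step 9 (Proposed new method). The chiral nickel catalyst may discriminate the two faces of the chromene poorly. The C7–Br bond may be borylated or reduced before it couples, the boryl-metal may add to the tropolone ring, or the β-aryloxy boronate may undergo β-aryloxide elimination. The fallback uses known chemistry and sets out from 7 and 12. An asymmetric intermolecular Heck arylation (Pd(OAc)2, BINAP, Ag2CO3, toluene, 60 °C) would put the aryl group on C2 and move the double bond to C3=C4 by β-hydride elimination toward the benzylic C4, giving the 2-aryl-2H-chromene F1. Hydroboration–oxidation (BH3·SMe2, THF, 0 °C; NaBO3), anti to the C2 aryl group, would give the 2,3-trans alcohol F2. Dess–Martin periodinane would give the flavan-3-one F3. L-Selectride/LiBr in THF at −78 °C would deliver hydride anti to the C2 aryl group, and the route is rejoined at 14.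

2. Step 2. Self-condensation of the pyrogallol, oligomerisation of the unprotected catechin quinone through its nucleophilic phloroglucinol ring, or loss of halogen during the oxidative cascade may outrun the cross-condensation. The fallback sets out from 3 and builds the benzotropolone from a discrete, protected quinone. Dichlorodiphenylmethane (neat, 170 °C) would protect the catechol as the diphenylmethylene ketal F4. NaH/BnBr would give the tribenzyl ether F5. AcOH/H2O at 80 °C would remove the ketal to give the catechol F6. o-Chloranil at −20 °C would give the o-quinone F7. Addition of 2 and a second charge of oxidant would give the bromobenzotropolone triol F8. Benzylation (BnBr, K2CO3, DMF) rejoins the route at 7.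

3. Step 12. The tropolone ring may be over-reduced, or cleavage of the eleven benzyl groups may stay incomplete on the catalyst surface. The fallback sets out from 16 and uses a non-reductive Lewis-acid debenzylation (BCl3, pentamethylbenzene as cation scavenger, CH2Cl2, −78 °C), which arrives directly at 17; this fallback makes no new compound (F0).

Further compounds

F1 | step 9 | 3,4,6-tris(benzyloxy)-7-[(2S)-5,7-bis(benzyloxy)-2H-chromen-2-yl]-1-[(2R,3R)-3,5,7-tris(benzyloxy)chroman-2-yl]-5H-benzo[7]annulen-5-one | C1=Cc2c(OCc3ccccc3)cc(OCc3ccccc3)cc2O[C@@H]1c1ccc2c([C@H]3Oc4cc(OCc5ccccc5)cc(OCc5ccccc5)c4C[C@H]3OCc3ccccc3)cc(OCc3ccccc3)c(OCc3ccccc3)c2c(=O)c1OCc1ccccc1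
F2 | step 9 | 3,4,6-tris(benzyloxy)-7-[(2R,3S)-5,7-bis(benzyloxy)-3-hydroxychroman-2-yl]-1-[(2R,3R)-3,5,7-tris(benzyloxy)chroman-2-yl]-5H-benzo[7]annulen-5-one | O[C@H]1Cc2c(OCc3ccccc3)cc(OCc3ccccc3)cc2O[C@@H]1c1ccc2c([C@H]3Oc4cc(OCc5ccccc5)cc(OCc5ccccc5)c4C[C@H]3OCc3ccccc3)cc(OCc3ccccc3)c(OCc3ccccc3)c2c(=O)c1OCc1ccccc1
F3 | step 9 | 3,4,6-tris(benzyloxy)-7-[(2R)-5,7-bis(benzyloxy)-3-oxochroman-2-yl]-1-[(2R,3R)-3,5,7-tris(benzyloxy)chroman-2-yl]-5H-benzo[7]annulen-5-one | O=C1Cc2c(OCc3ccccc3)cc(OCc3ccccc3)cc2O[C@@H]1c1ccc2c([C@H]3Oc4cc(OCc5ccccc5)cc(OCc5ccccc5)c4C[C@H]3OCc3ccccc3)cc(OCc3ccccc3)c(OCc3ccccc3)c2c(=O)c1OCc1ccccc1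
F4 | step 2 | (2R,3R)-2-(2,2-diphenyl-1,3-benzodioxol-5-yl)chromane-3,5,7-triol | O[C@@H]1Cc2c(O)cc(O)cc2O[C@@H]1c1ccc2OC(c3ccccc3)(c3ccccc3)Oc2c1
F5 | step 2 | (2R,3R)-3,5,7-tris(benzyloxy)-2-(2,2-diphenyl-1,3-benzodioxol-5-yl)chromane | O(Cc1ccccc1)[C@@H]1Cc2c(OCc3ccccc3)cc(OCc3ccccc3)cc2O[C@@H]1c1ccc2OC(c3ccccc3)(c3ccccc3)Oc2c1
F6 | step 2 | 4-[(2R,3R)-3,5,7-tris(benzyloxy)chroman-2-yl]benzene-1,2-diol | O(Cc1ccccc1)[C@@H]1Cc2c(OCc3ccccc3)cc(OCc3ccccc3)cc2O[C@@H]1c1ccc(O)c(O)c1
F7 | step 2 | 4-[(2R,3R)-3,5,7-tris(benzyloxy)chroman-2-yl]cyclohexa-3,5-diene-1,2-dione | O(Cc1ccccc1)[C@@H]1Cc2c(OCc3ccccc3)cc(OCc3ccccc3)cc2O[C@@H]1C1=CC(=O)C(=O)C=C1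
F8 | step 2 | 7-bromo-3,4,6-trihydroxy-1-[(2R,3R)-3,5,7-tris(benzyloxy)chroman-2-yl]-5H-benzo[7]annulen-5-one | Brc1ccc2c([C@H]3Oc4cc(OCc5ccccc5)cc(OCc5ccccc5)c4C[C@H]3OCc3ccccc3)cc(O)c(O)c2c(=O)c1O
F0 | step 12 | none | none
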